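**Plan**
Target numbering (bicyclo[3.3.1]nonane): C1 bridgehead C–OH, C2, C3 (N), C4 (OH), C5 bridgehead H, C6 (OH), C7–C8 epoxide, C9 ketone; ring A = C1–C2–C3–C4–C5–C9, ring B = C1–C9–C5–C6–C7–C8.
Cuts: the amide N–CO bond (made last), then the C4–C5 bond of ring A. The triad C9(=O)–C5(H)–C4 (a ketone carbon next to a bridgehead CH that carries a carbinol carbon) is the product pattern of a pinacol-type 1,2-shift of C4 from C9 to C5.
That shift turns the cyclopentane C1–C2–C3–C4–C9 of a cis-hydrindane-7a-ol 7-mesylate into ring A and the fused bicycle into the bridged one. The hydrindane is the dearomatised 2-aminoindan-1-ol obtained from O-methyl-L-tyrosine by Friedel–Crafts closure of the C4–C9 bond.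
Forward order: arene (future ring B) → five-membered ring → Birch dearomatisation and oxygenation of ring B → ring expansion 5 → 6 (ring A and the bicycle) → N-acylation with the separately made enoic acid → desilylation.
Stereochemistry: C3 from L-tyrosine; C4–OH by hydride addition anti to the C3 amide; C1–OH by epoxidation directed by C4–OH; epoxide, C6–OH and the cis-diol relayed from C1–OH by hydroxyl-directed reactions; C5 by the stereospecific shift (inversion at the terminus, retention in C4).

Key step: step 13

Remark: indane numbering is used for the bicyclic precursors (indane C1, C2, C3, C3a, C4, C5, C6, C7, C7a = target C4, C3, C2, C1, C8, C7, C6, C5, C9). Compounds 1, 21, 22 and 25 are assumed to be commercial.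

Step 1
Reactants: 1 O-methyl-L-tyrosine
Product: 2 N-trifluoroacetyl-O-methyl-L-tyrosine
Conditions: CF3CO2Et, Et3N, MeOH, rt; acidic work-up
Reagents that add atoms: ethyl trifluoroacetate, CCOC(=O)C(F)(F)F
Why: Aminolysis of the activated ester gives the trifluoroacetamide, an N-protecting group that survives AlCl3 and disfavours azlactone formation, so the α-centre should pass intact through the next step.

Step 2
Reactants: 2 N-trifluoroacetyl-O-methyl-L-tyrosine
Product: 4 (S)-6-methoxy-2-(trifluoroacetamido)indan-1-one, via acid chloride 3 (not isolated)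
Conditions: (COCl)2, cat. DMF, CH2Cl2, 0 °C; then AlCl3, CH2Cl2, 0 °C to rt
Reagents that add atoms: none
Why: Intramolecular Friedel–Crafts acylation ortho to the side chain closes the five-membered ring, as in the preparation of 6-methoxyindan-1-one from 3-(4-methoxyphenyl)propanoyl chloride, and forms the future C4–C9 bond without touching the tyrosine stereocentre.

Step 3
Reactants: 4 (S)-6-methoxy-2-(trifluoroacetamido)indan-1-one
Product: 6 (1R,2S)-2-amino-6-methoxyindan-1-ol (OH and NH2 cis), via trifluoroacetamido alcohol 5 (not isolated)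
Conditions: LiBH(s-Bu)3, THF, −78 °C; then K2CO3, MeOH/H2O, 40 °C
Reagents that add atoms: none
Why: The bulky hydride should add to the indanone carbonyl from the face opposite to the C2 amide and so set the C1 carbinol cis to nitrogen, and carbonate solvolysis then removes the trifluoroacetyl group, which would not survive dissolving metal.

Step 4
Reactants: 6 (1R,2S)-2-amino-6-methoxyindan-1-ol
Product: 7 (1R,2S)-2-amino-6-methoxy-2,3,4,7-tetrahydro-1H-inden-1-ol (alkenes C3a=C7a and C5=C6)
Conditions: Li, t-BuOH, NH3(l)/THF, −78 to −33 °C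
Reagents that add atoms: none
Why: Birch reduction of the anisole ring should protonate C4 and C7 and leave the methyl enol ether and the tetrasubstituted ring-fusion alkene, with the benzylic oxygen shielded from hydrogenolysis as its lithium alkoxide.

Step 5
Reactants: 7 (1R,2S)-2-amino-6-methoxy-2,3,4,7-tetrahydro-1H-inden-1-ol
Product: 9 benzyl N-[(1R,2S)-1-hydroxy-6-oxo-2,3,4,5,6,7-hexahydro-1H-inden-2-yl]carbamate, via N-Cbz enol ether 8 (not isolated)
Conditions: CbzCl, NaHCO3, THF/H2O, 0 °C; then (CO2H)2, THF/H2O, rt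
Reagents that add atoms: benzyl chloroformate, O=C(Cl)OCc1ccccc1; water, O
Why: Schotten–Baumann carbamoylation of the amine followed by mild acid hydrolysis of the enol ether should give the non-conjugated β,γ-enone without moving the ring-fusion alkene, as in the Birch route to 19-nor steroids.

Step 6
Reactants: 9 benzyl N-[(1R,2S)-1-hydroxy-6-oxo-2,3,4,5,6,7-hexahydro-1H-inden-2-yl]carbamate
Product: 11 benzyl N-[(2S)-1,3a-dihydroxy-6-oxo-2,3,3a,4,5,6-hexahydro-1H-inden-2-yl]carbamate (1-OH, 2-NHCbz and 3a-OH all cis; enone C6(=O)–C7=C7a), via 3a,7a-epoxide 10 (not isolated)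
Conditions: mCPBA, NaHCO3, CH2Cl2, 0 °C; then Et3N, rt
Reagents that add atoms: 3-chloroperbenzoic acid, O=C(OO)c1cccc(Cl)c1
Why: Hydroxyl-directed peracid epoxidation of the tetrasubstituted alkene syn to the allylic C1 hydroxyl and the cis carbamate, followed by E1cB opening of the β,γ-epoxy ketone from the C7 enolate (known for 5,10-epoxy-3-keto steroids), should set the 3a carbinol cis to O1 and N2 and fix the enone position.

Step 7
Reactants: 11 the 1,3a-diol enone
Product: 12 the 1-O-tert-butyldimethylsilyl ether of 11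
Conditions: TBSCl, imidazole, DMF, rt
Reagents that add atoms: tert-butyldimethylsilyl chloride, CC(C)(C)[Si](C)(C)Cl
Why: Silylation should take place only at the secondary C1 hydroxyl and leave the tertiary 3a hydroxyl free as a directing group, while protecting the allylic carbinol against DDQ and later sulfonylation.

Step 8
Reactants: 12 the 1-O-silyl enone
Product: 13 benzyl N-[(2S)-1-(tert-butyldimethylsilyloxy)-3a-hydroxy-6-oxo-2,3,3a,6-tetrahydro-1H-inden-2-yl]carbamate (quinol-type dienone, alkenes C4=C5 and C7=C7a)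
Conditions: DDQ, 1,4-dioxane, 90 °C
Reagents that add atoms: none
Why: DDQ dehydrogenation of a cyclohexenone on its saturated side, the reaction that converts steroidal 4-en-3-ones into 1,4-dien-3-ones, should give the cross-conjugated dienone, since C7a carries no hydrogen.

Step 9
Reactants: 13 the quinol-type dienone
Product: 14 the 4,5-epoxide of 13 (epoxide oxygen cis to 3a-OH)
Conditions: t-BuOOH, DBU, CH2Cl2, 0 °C
Reagents that add atoms: tert-butyl hydroperoxide, CC(C)(C)OO
Why: Nucleophilic (Weitz–Scheffer) epoxidation should occur at the disubstituted enone, whose β-carbon C4 is a CH whereas C7a is fully substituted, and syn to the hydrogen-bonding tertiary hydroxyl, as is known for 4-hydroxycyclohexadienones.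

Step 10
Reactants: 14 the epoxy enone
Product: 15 the 6-alcohol (6-OH cis to the epoxide and to 3a-OH; alkene C7=C7a)
Conditions: NaBH4, CeCl3·7H2O, MeOH, −78 °C
Reagents that add atoms: none
Why: Luche 1,2-reduction of the enone carbonyl should take the hydride from the face anti to the neighbouring epoxide oxygen and so give the cis epoxy alcohol.

Step 11
Reactants: 15 the allylic alcohol
Product: 16 the 3a,6,7,7a-tetraol (all four hydroxyls and the epoxide oxygen on one face; C1 and C3 bridge carbons on the other)
Conditions: OsO4 (1.05 equiv), TMEDA, CH2Cl2, −78 °C; then aq. Na2SO3, THF, rt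
Reagents that add atoms: osmium tetroxide, O=[Os](=O)(=O)=O
Why: Hydrogen-bond-directed dihydroxylation with the OsO4·TMEDA complex should deliver both oxygens syn to the allylic 6-OH and 3a-OH, giving the cis-fused hydrindane with the 7a carbinol and the C7 oxygen on the face opposite to C1.

Step 12
Reactants: 16 the tetraol
Product: 17 the 6-O-tert-butyldimethylsilyl ether of 16 (free OH at C3a, C7 and C7a)
Conditions: TBSCl (1.1 equiv), imidazole, DMF, −20 to 0 °C
Reagents that add atoms: tert-butyldimethylsilyl chloride, CC(C)(C)[Si](C)(C)Cl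
Why: The bulky silyl chloride should select the C6 hydroxyl over the C7 hydroxyl, which is neopentyl-like next to the fully substituted C7a, and the ether later prevents a hydride shift from C6.

Step 13
Reactants: 17 the 6-O-silyl triol
Product: 19 benzyl N-[4,6-bis(tert-butyldimethylsilyloxy)-7,8-epoxy-1-hydroxy-9-oxobicyclo[3.3.1]nonan-3-yl]carbamate (configuration of the target), via 7-mesylate 18 (not isolated)
Conditions: MsCl, Et3N, CH2Cl2, −20 °C; then KOt-Bu, THF, −40 to 0 °C
Reagents that add atoms: none
Why: Mesylation of the only free secondary hydroxyl (C7) and deprotonation give the C7a alkoxide, whose push drives a concerted 1,2-shift of the antiperiplanar C7a–C1 bond to C7 with loss of mesylate, leaving the C9 ketone. The closest known reaction type is the base-mediated pinacol-type (semipinacol) ring expansion of cyclic cis-1,2-diol monosulfonates. The cyclopentane C1–C2–C3–C3a–C7a is enlarged to the cyclohexanone ring A by insertion of C7 into the C7a–C1 bond through a three-centre transition state, so the ring closes by an alkyl shift and not by an exo or endo cyclisation, and the fused hydrindane becomes the bridged bicycle. The one new stereocentre, bridgehead C5 (former C7), is set with inversion because C1 enters anti to the leaving group, while the migrating carbon keeps its configuration, so the cis ring fusion and cis-diol of step 11 fix it. The step needs migration of C1 and not of the ring-fusion bond C7a–C3a (ring contraction, or Grob fragmentation from the C3a alkoxide); this should be secured by the half-chair with axial mesylate and C1 trans-diaxial to it, favoured because the other half-chair puts 7a-OH and 6-OTBS in a 1,3-diaxial clash. The C6 silyl ether blocks a hydride shift, and the cis epoxy alcohol cannot undergo Payne rearrangement.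

Step 14
Reactants: 19 the N-Cbz bicyclic ketone
Product: 20 3-amino-4,6-bis(tert-butyldimethylsilyloxy)-7,8-epoxy-1-hydroxybicyclo[3.3.1]nonan-9-one
Conditions: H2 (1 atm), Pd/C, EtOAc, rt
Reagents that add atoms: none
Why: Hydrogenolysis of the benzyl carbamate should free the amine under neutral conditions that leave the epoxide, the ketone and the silyl ethers alone, and no alkene is present yet.

Step 15
Reactants: 21 hex-5-enenitrile; 22 pentylmagnesium bromide
Product: 24 undec-1-en-6-one, via magnesium ketimine 23 (not isolated)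
Conditions: Et2O, 0 °C to reflux; then 2 M HCl, rt
Reagents that add atoms: water, O
Why: Grignard addition to the nitrile stops at the N-magnesio imine, whose hydrolysis gives the ketone without over-addition.

Step 16
Reactants: 24 undec-1-en-6-one; 25 acrylic acid
Product: 26 (E)-7-oxododec-2-enoic acid
Conditions: second-generation Grubbs catalyst (3 mol %), CH2Cl2, 40 °C
Reagents that add atoms: none
Why: Cross-metathesis of a terminal alkene with acrylic acid should give the E-configured 2-enoic acid selectively and tolerates the remote ketone.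

Step 17
Reactants: 20 the amine; 26 (E)-7-oxododec-2-enoic acid
Product: 27 4,6-bis-O-(tert-butyldimethylsilyl) derivative of the target
Conditions: EDC·HCl, HOBt, i-Pr2NEt, CH2Cl2, 0 °C to rt
Reagents that add atoms: none
Why: Carbodiimide and HOBt coupling should acylate the primary amine in preference to the tertiary hydroxyl, and 1,2-acylation by the active ester is faster than aza-Michael addition.

Step 18
Reactants: 27 bis-silylated target
Product: 28 target
Conditions: HF·pyridine, pyridine/THF, 0 °C to rt
Reagents that add atoms: none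
Why: Buffered fluoride desilylation should free the two secondary hydroxyls without base, so that retro-aldol cleavage of the β-hydroxy ketone, α-ketol shift and epoxide opening are avoided.

**Compound list**
1 | O-methyl-L-tyrosine | N[C@@H](Cc1ccc(OC)cc1)C(=O)O | starting material
2 | N-trifluoroacetyl-O-methyl-L-tyrosine | O=C(N[C@@H](Cc1ccc(OC)cc1)C(=O)O)C(F)(F)F | intermediate
3 | N-trifluoroacetyl-O-methyl-L-tyrosyl chloride | O=C(N[C@@H](Cc1ccc(OC)cc1)C(=O)Cl)C(F)(F)F | intermediate
4 | (S)-6-methoxy-2-(trifluoroacetamido)indan-1-one | O=C(N[C@H]1Cc2ccc(OC)cc2C1=O)C(F)(F)F | intermediate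
5 | (1R,2S)-6-methoxy-2-(trifluoroacetamido)indan-1-ol (cis) | O=C(N[C@H]1Cc2ccc(OC)cc2[C@H]1O)C(F)(F)F | intermediate
6 | (1R,2S)-2-amino-6-methoxyindan-1-ol (cis) | N[C@H]1Cc2ccc(OC)cc2[C@H]1O | intermediate
7 | (1R,2S)-2-amino-6-methoxy-2,3,4,7-tetrahydro-1H-inden-1-ol | N[C@H]1CC2=C(CC(OC)=CC2)[C@H]1O | intermediate
8 | benzyl N-[(1R,2S)-1-hydroxy-6-methoxy-2,3,4,7-tetrahydro-1H-inden-2-yl]carbamate | O=C(OCc1ccccc1)N[C@H]1CC2=C(CC(OC)=CC2)[C@H]1O | intermediate
9 | benzyl N-[(1R,2S)-1-hydroxy-6-oxo-2,3,4,5,6,7-hexahydro-1H-inden-2-yl]carbamate | O=C(OCc1ccccc1)N[C@H]1CC2=C(CC(=O)CC2)[C@H]1O | intermediate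
10 | 3a,7a-epoxide of 9, epoxide oxygen cis to 1-OH and 2-NHCbz | O=C(OCc1ccccc1)N[C@H]1C[C@@]23O[C@@]2(CC(=O)CC3)[C@H]1O | intermediate
11 | benzyl N-[(2S)-1,3a-dihydroxy-6-oxo-2,3,3a,4,5,6-hexahydro-1H-inden-2-yl]carbamate, 1-OH, 2-NHCbz and 3a-OH all cis | O=C(OCc1ccccc1)N[C@H]1C[C@]2(O)CCC(=O)C=C2[C@H]1O | intermediate
12 | 1-O-tert-butyldimethylsilyl ether of 11 | O=C(OCc1ccccc1)N[C@H]1C[C@]2(O)CCC(=O)C=C2[C@H]1O[Si](C)(C)C(C)(C)C | intermediate
13 | quinol-type dienone, 4,5-didehydro-12 | O=C(OCc1ccccc1)N[C@H]1C[C@]2(O)C=CC(=O)C=C2[C@H]1O[Si](C)(C)C(C)(C)C | intermediate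
14 | 4,5-epoxide of 13, epoxide cis to 3a-OH | O=C(OCc1ccccc1)N[C@H]1C[C@]2(O)[C@H]3O[C@H]3C(=O)C=C2[C@H]1O[Si](C)(C)C(C)(C)C | intermediate
15 | 6-alcohol from 14, 6-OH cis to epoxide and 3a-OH | O=C(OCc1ccccc1)N[C@H]1C[C@]2(O)[C@H]3O[C@H]3[C@@H](O)C=C2[C@H]1O[Si](C)(C)C(C)(C)C | intermediate
16 | 3a,6,7,7a-tetraol, all hydroxyls and the epoxide on one face | O=C(OCc1ccccc1)N[C@H]1C[C@]2(O)[C@H]3O[C@H]3[C@@H](O)[C@@H](O)[C@]2(O)[C@H]1O[Si](C)(C)C(C)(C)C | intermediate
17 | 6-O-tert-butyldimethylsilyl ether of 16 | O=C(OCc1ccccc1)N[C@H]1C[C@]2(O)[C@H]3O[C@H]3[C@@H](O[Si](C)(C)C(C)(C)C)[C@@H](O)[C@]2(O)[C@H]1O[Si](C)(C)C(C)(C)C | intermediate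
18 | 7-O-methanesulfonate of 17 | O=C(OCc1ccccc1)N[C@H]1C[C@]2(O)[C@H]3O[C@H]3[C@@H](O[Si](C)(C)C(C)(C)C)[C@@H](OS(C)(=O)=O)[C@]2(O)[C@H]1O[Si](C)(C)C(C)(C)C | intermediate
19 | benzyl N-[4,6-bis(tert-butyldimethylsilyloxy)-7,8-epoxy-1-hydroxy-9-oxobicyclo[3.3.1]nonan-3-yl]carbamate | O=C(OCc1ccccc1)N[C@H]1C[C@@]2(O)C(=O)[C@H]([C@H](O[Si](C)(C)C(C)(C)C)[C@@H]3O[C@@H]32)[C@H]1O[Si](C)(C)C(C)(C)C | intermediate
20 | 3-amino-4,6-bis(tert-butyldimethylsilyloxy)-7,8-epoxy-1-hydroxybicyclo[3.3.1]nonan-9-one | N[C@H]1C[C@@]2(O)C(=O)[C@H]([C@H](O[Si](C)(C)C(C)(C)C)[C@@H]3O[C@@H]32)[C@H]1O[Si](C)(C)C(C)(C)C | intermediate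
21 | hex-5-enenitrile | C=CCCCC#N | starting material
22 | pentylmagnesium bromide | CCCCC[Mg]Br | starting material
23 | N-bromomagnesio imine of undec-1-en-6-one | C=CCCCC(=N[Mg]Br)CCCCC | intermediate
24 | undec-1-en-6-one | C=CCCCC(=O)CCCCC | intermediate
25 | acrylic acid | C=CC(=O)O | starting material
26 | (E)-7-oxododec-2-enoic acid | CCCCCC(=O)CCC/C=C/C(=O)O | intermediate
27 | 4,6-bis-O-(tert-butyldimethylsilyl) derivative of the target | CCCCCC(=O)CCC/C=C/C(=O)N[C@H]1C[C@@]2(O)C(=O)[C@H]([C@H](O[Si](C)(C)C(C)(C)C)[C@@H]3O[C@@H]32)[C@H]1O[Si](C)(C)C(C)(C)C | intermediate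
28 | target | CCCCCC(=O)CCC/C=C/C(=O)N[C@H]1C[C@@]2(O)C(=O)[C@H]([C@H](O)[C@@H]3O[C@@H]32)[C@H]1O | target

**Step count**
Total: 18 steps. Longest linear sequence: 16 steps (1–14, 17, 18); steps 15 and 16 make the acid 26.

**Steps most likely to fail**

Step 13. The rearrangement may run through the other half-chair, with the mesylate equatorial. The ring-fusion bond C7a–C3a then lies anti to the leaving group, and ring contraction or a Grob-type fragmentation started by the C3a alkoxide would compete with the C1 shift.

Step 11. The osmium reagent may approach from the face opposite to the hydroxyls, which is not shielded by the C1 silyl ether, or may fail to react at the congested trisubstituted alkene. The fallback removes the blocking group first. It sets out from 15: Bu4NF should give the triol F5, in which three syn hydroxyls flank the alkene and nothing shields that face, and OsO4 with TMEDA the pentaol F6. TBSOTf (2 equiv) with 2,6-lutidine at −78 °C should then silylate the two less hindered secondary hydroxyls at C1 and C6, because the C7 hydroxyl lies between the quaternary C7a and the silylated C6, and the route is rejoined at 17.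

Step 12. Silylation may occur at the C7 hydroxyl or at both secondary hydroxyls. The fallback uses one cyclic group to protect O6 and activate O7 at once. It sets out from 16: SOCl2 with Et3N should give the cyclic sulfite F2 on the only cis-diol made of two secondary hydroxyls, and RuCl3 (cat.) with NaIO4 the cyclic sulfate F3. KOt-Bu should then trigger the same 1,2-shift with opening of the sulfate at C7 to the ring-expanded sulfate monoester potassium salt F4. Hydrolysis with catalytic H2SO4 in wet THF should give the 6-alcohol F1, and silylation with TBSOTf and 2,6-lutidine rejoins the route at 19.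

**Further compounds**
F1 | step 12 | benzyl N-[4-(tert-butyldimethylsilyloxy)-7,8-epoxy-1,6-dihydroxy-9-oxobicyclo[3.3.1]nonan-3-yl]carbamate | O=C(OCc1ccccc1)N[C@H]1C[C@@]2(O)C(=O)[C@H]([C@H](O)[C@@H]3O[C@@H]32)[C@H]1O[Si](C)(C)C(C)(C)C
F2 | step 12 | 6,7-cyclic sulfite of 16 | O=C(OCc1ccccc1)N[C@H]1C[C@]2(O)[C@H]3O[C@H]3[C@H]4OS(=O)O[C@H]4[C@]2(O)[C@H]1O[Si](C)(C)C(C)(C)C
F3 | step 12 | 6,7-cyclic sulfate of 16 | O=C(OCc1ccccc1)N[C@H]1C[C@]2(O)[C@H]3O[C@H]3[C@H]4OS(=O)(=O)O[C@H]4[C@]2(O)[C@H]1O[Si](C)(C)C(C)(C)C
F4 | step 12 | potassium salt of the 6-O-sulfate of F1 | O=C(OCc1ccccc1)N[C@H]1C[C@@]2(O)C(=O)[C@H]([C@H](OS(=O)(=O)[O-])[C@@H]3O[C@@H]32)[C@H]1O[Si](C)(C)C(C)(C)C.[K+]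
F5 | step 11 | 1,3a,6-triol from desilylation of 15 | O=C(OCc1ccccc1)N[C@H]1C[C@]2(O)[C@H]3O[C@H]3[C@@H](O)C=C2[C@H]1O
F6 | step 11 | 1,3a,6,7,7a-pentaol, all hydroxyls and the epoxide on one face | O=C(OCc1ccccc1)N[C@H]1C[C@]2(O)[C@H]3O[C@H]3[C@@H](O)[C@@H](O)[C@]2(O)[C@H]1O
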